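**Plan**

1. Cuts: (i) the ester C–O bond at C5 of the cyclohexene, read as opening of a 4,5-epoxide by the free acid; (ii) the aryl C4–vinyl bond (carboxylate-directed C–H olefination); (iii) the C2–C3 bond of the dihydrobenzofuran (carbene C–H insertion); (iv) the C1–C6 bond of the cyclohexene (one-carbon ring expansion).
2. Enabling feature: in the cyclohexene, C1(CO2H)=C2H next to the C6 methylene is the dehydrated form of a β-keto ester (C2 ketone, C1 ester). That is the footprint of inserting a diazoacetate carbon into the C(=O)–CH2 bond of a cyclopentanone that already carries the three contiguous oxygens (future C3, C4, C5).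
3. Carbocycle, forward: silyloxycyclopentenone 1 → trioxygenated cyclopentanone 3 → ring expansion to cyclohexanone 9 → cyclohexene 12 → triol 13 → epoxy alcohol 14.
4. Heterocycle, forward: Claisen, Mitsunobu and ozonolysis give aryl diazoacetate 23 → cis-dihydrobenzofuran 24 → acid 25 → C4 acrylate 28; then 28 + 14 → 29 → global desilylation → 30.
5. Stereochemistry: C5 comes from commercial (R)-1; C3/C4 from anti dihydroxylation; C5 is inverted twice (epoxide closure, carboxylate opening). C2/C3 of the dihydrobenzofuran (cis, 2S,3R) come from the chiral dirhodium catalyst; the E-alkene from β-hydride elimination. The epimerisable C3 is never acyl-activated and never exposed to base as an ester.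

Key step: step 6

Remark: the sense of induction in step 18 is assigned by analogy with the parent 2-benzyloxyphenyl diazoacetate series; should the (2R,3S) antipode form, Rh2(S-PTTL)4 is used instead. The carbinol centre of 8 and C1/C2 of 9–11 form as mixtures that converge in steps 6 and 8, so their SMILES leave these centres undefined.

**Route**

Step 1
Reactants: 1 (R)-4-(tert-butyldimethylsilyloxy)cyclopent-2-en-1-one
Product: 2 (2S,3R,4R)-4-(tert-butyldimethylsilyloxy)-2,3-dihydroxycyclopentan-1-one
Conditions: OsO4 (1 mol%), NMO, citric acid, t-BuOH/H2O, rt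
Reagents that add atoms: N-methylmorpholine N-oxide, C[N+]1([O-])CCOCC1; water, O; osmium tetroxide (catalytic oxygen carrier), O=[Os](=O)(=O)=O
Why: Upjohn-type cis-dihydroxylation (citric acid-buffered for an electron-poor enone) should add both hydroxyls anti to the allylic silyloxy group, so the new C2 and C3 centres (future C3 and C4 of the cyclohexene) are cis to each other and trans to the C4 oxygen (future C5) by substrate control.

Step 2
Reactants: 2 (2S,3R,4R)-4-(tert-butyldimethylsilyloxy)-2,3-dihydroxycyclopentan-1-one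
Product: 3 (2S,3R,4R)-4-(tert-butyldimethylsilyloxy)-2,3-(isopropylidenedioxy)cyclopentan-1-one
Conditions: 2,2-dimethoxypropane, PPTS (cat.), CH2Cl2, rt
Reagents that add atoms: 2,2-dimethoxypropane, COC(C)(C)OC
Why: Acid-catalysed transketalisation closes the cis-fused dioxolane on the cis-1,2-diol, which removes the β-hydroxy ketone liability without touching a stereocentre.

Step 3
Reactants: 4 2-(trimethylsilyl)ethanol; 5 bromoacetyl bromide
Product: 6 2-(trimethylsilyl)ethyl bromoacetate
Conditions: pyridine, CH2Cl2, 0 °C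
Reagents that add atoms: none
Why: O-acylation of a primary alcohol by an acyl bromide (esterification) under pyridine buffering.

Step 4
Reactants: 6 2-(trimethylsilyl)ethyl bromoacetate
Product: 7 2-(trimethylsilyl)ethyl diazoacetate
Conditions: N,N'-ditosylhydrazine, DBU, THF, 0 °C
Reagents that add atoms: N,N'-ditosylhydrazine, Cc1ccc(cc1)S(=O)(=O)NNS(=O)(=O)c1ccc(C)cc1
Why: Fukuyama diazoacetate synthesis: the bis-sulfonyl hydrazide is N-alkylated by the bromoacetate and DBU then expels two sulfinates to unveil the diazo group.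

Step 5
Reactants: 3 (2S,3R,4R)-4-(tert-butyldimethylsilyloxy)-2,3-(isopropylidenedioxy)cyclopentan-1-one; 7 2-(trimethylsilyl)ethyl diazoacetate
Product: 8 2-(trimethylsilyl)ethyl 2-diazo-2-[(2S,3R,4R)-4-(tert-butyldimethylsilyloxy)-1-hydroxy-2,3-(isopropylidenedioxy)cyclopentyl]acetate (C1 epimers)
Conditions: LDA, THF, −78 °C; then 3; NH4Cl quench
Reagents that add atoms: none
Why: Aldol-type addition of the lithiated diazoacetate to the ketone at −78 °C should outrun enolisation and β-elimination of the silyloxy group; the new carbinol centre (attack expected anti to the dioxolane) is destroyed in step 6 and need not be controlled.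

Step 6
Reactants: 8 2-(trimethylsilyl)ethyl 2-diazo-2-[(2S,3R,4R)-4-(tert-butyldimethylsilyloxy)-1-hydroxy-2,3-(isopropylidenedioxy)cyclopentyl]acetate
Product: 9 2-(trimethylsilyl)ethyl (3S,4R,5R)-5-(tert-butyldimethylsilyloxy)-3,4-(isopropylidenedioxy)-2-oxocyclohexane-1-carboxylate (C1 epimers and enol)
Conditions: Rh2(OAc)4 (1 mol%), CH2Cl2, 0 °C → rt
Reagents that add atoms: none
Why: Rh2(OAc)4 converts the diazo group of 8 into an electrophilic rhodium carbenoid, and the cyclopentane bond from the carbinol carbon to the ring CH2 shifts to the carbene carbon as the carbinol collapses to a ketone, so the former diazo carbon becomes ring carbon C1 bearing the ester and the carbinol carbon becomes the C2 ketone. The closest known reaction type is the dirhodium-catalysed ring expansion of α-diazo-β-hydroxy esters made from cyclic ketones, a semipinacol-type one-carbon homologation. No ring is closed in the usual sense: the six-membered ring arises from the five-membered one by 1,2-migration of the ring methylene (future C6) from the carbinol carbon to the carbenoid carbon. The only new stereocentre, C1 between the two carbonyls, is enolisable and is left uncontrolled because it becomes sp2 in step 8, while C3, C4 and C5 are spectators and keep the configuration set in step 1. The step needs regioselectivity between the two ring bonds at the carbinol carbon, and the bond to the dioxolane carbon (future C3) carries an α-oxygen and a further β-oxygen whose inductive withdrawal should lower its migratory aptitude towards the electron-poor carbenoid, so the unsubstituted CH2 should migrate. It also needs chemoselectivity over O–H insertion and loss of the silyloxy group, which the fast intramolecular shift of a tertiary β-hydroxy carbenoid and the neutral, base-free medium should secure.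

Step 7
Reactants: 9 2-(trimethylsilyl)ethyl (3S,4R,5R)-5-(tert-butyldimethylsilyloxy)-3,4-(isopropylidenedioxy)-2-oxocyclohexane-1-carboxylate
Product: 10 2-(trimethylsilyl)ethyl 5-(tert-butyldimethylsilyloxy)-2-hydroxy-3,4-(isopropylidenedioxy)cyclohexane-1-carboxylate (C1/C2 diastereomers; C3–C5 as in 9)
Conditions: NaBH4, THF/MeOH, −20 °C
Reagents that add atoms: none
Why: Chemoselective borohydride reduction of the ketone of a β-keto ester beside the ester; the new C2 carbinol centre is formed as a mixture that converges in step 8.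

Step 8
Reactants: 10 2-(trimethylsilyl)ethyl 5-(tert-butyldimethylsilyloxy)-2-hydroxy-3,4-(isopropylidenedioxy)cyclohexane-1-carboxylate
Product: 12 2-(trimethylsilyl)ethyl 5-O-(tert-butyldimethylsilyl)-3,4-O-isopropylidene-shikimate, via the C2 mesylate 11 (not isolated)
Conditions: MsCl, Et3N, CH2Cl2, 0 °C; then DBU, rt
Reagents that add atoms: none
Why: Mesylation followed by DBU-induced E1cB elimination through the ester enolate places the double bond between C1 and C2 in conjugation with the ester and erases the uncontrolled C1/C2 centres; the silyl ether and acetonide are inert to amine bases.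

Step 9
Reactants: 12 2-(trimethylsilyl)ethyl 5-O-(tert-butyldimethylsilyl)-3,4-O-isopropylidene-shikimate
Product: 13 2-(trimethylsilyl)ethyl shikimate, (3R,4S,5R)
Conditions: 2 M aq. HCl/THF, rt
Reagents that add atoms: none
Why: Dilute aqueous acid hydrolyses the dioxolane and the secondary TBS ether (acetal hydrolysis and desilylation) while the TMSE ester and the allylic alcohol should tolerate it at room temperature; no stereocentre is touched.

Step 10
Reactants: 13 2-(trimethylsilyl)ethyl shikimate
Product: 14 2-(trimethylsilyl)ethyl (3R,4R,5S)-4,5-epoxy-3-hydroxycyclohex-1-ene-1-carboxylate (epoxide cis to the 3-OH)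
Conditions: PPh3, DIAD, THF, 0 °C → rt
Reagents that add atoms: none
Why: Mitsunobu cyclodehydration, known for shikimate esters: the non-allylic C5 hydroxyl is activated as the oxyphosphonium and displaced by the trans-vicinal C4 hydroxyl with inversion at C5, giving the 4,5-epoxide cis to the C3 hydroxyl.

Step 11
Reactants: 15 2-(allyloxy)phenol
Product: 16 1-(allyloxy)-2-(triisopropylsilyloxy)benzene
Conditions: TIPSCl, imidazole, DMF, rt
Reagents that add atoms: triisopropylsilyl chloride, CC(C)[Si](Cl)(C(C)C)C(C)C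
Why: Imidazole-promoted silylation of a phenol.

Step 12
Reactants: 16 1-(allyloxy)-2-(triisopropylsilyloxy)benzene
Product: 17 2-allyl-6-(triisopropylsilyloxy)phenol
Conditions: N,N-diethylaniline, 200 °C
Reagents that add atoms: none
Why: Aromatic Claisen rearrangement: the [3,3] shift can only end at the single free ortho position, and tautomerisation gives the phenol flanked by allyl and silyloxy groups.

Step 13
Reactants: 18 3,4-dihydroxybenzaldehyde
Product: 19 3,4-bis(triisopropylsilyloxy)benzaldehyde
Conditions: TIPSCl (2.4 equiv), imidazole, DMF, rt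
Reagents that add atoms: triisopropylsilyl chloride, CC(C)[Si](Cl)(C(C)C)C(C)C
Why: Imidazole-promoted silylation of both phenols.

Step 14
Reactants: 19 3,4-bis(triisopropylsilyloxy)benzaldehyde
Product: 20 [3,4-bis(triisopropylsilyloxy)phenyl]methanol
Conditions: NaBH4, THF/MeOH, 0 °C
Reagents that add atoms: none
Why: Borohydride reduction of an aryl aldehyde to the benzylic alcohol.

Step 15
Reactants: 17 2-allyl-6-(triisopropylsilyloxy)phenol; 20 [3,4-bis(triisopropylsilyloxy)phenyl]methanol
Product: 21 1-allyl-2-{[3,4-bis(triisopropylsilyloxy)benzyl]oxy}-3-(triisopropylsilyloxy)benzene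
Conditions: PPh3, DIAD, toluene, 0 °C → rt
Reagents that add atoms: none
Why: Mitsunobu etherification of the hindered phenol with the primary benzylic alcohol under neutral conditions avoids the base-induced silyl migration between the catechol oxygens that a carbonate alkylation would risk.

Step 16
Reactants: 21 1-allyl-2-{[3,4-bis(triisopropylsilyloxy)benzyl]oxy}-3-(triisopropylsilyloxy)benzene
Product: 22 methyl 2-{2-[3,4-bis(triisopropylsilyloxy)benzyloxy]-3-(triisopropylsilyloxy)phenyl}acetate
Conditions: O3, 2.5 M NaOH in MeOH, CH2Cl2, −78 °C (Sudan red indicator)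
Reagents that add atoms: ozone, [O-][O+]=O; methanol, CO
Why: Marshall ozonolysis in methanolic NaOH cleaves the terminal alkene and oxidises the aldehyde methyl hemiacetal in situ to the methyl arylacetate; indicator-controlled dosing at −78 °C should spare the electron-rich rings and the aryl silyl ethers.

Step 17
Reactants: 22 methyl 2-{2-[3,4-bis(triisopropylsilyloxy)benzyloxy]-3-(triisopropylsilyloxy)phenyl}acetate
Product: 23 methyl 2-diazo-2-{2-[3,4-bis(triisopropylsilyloxy)benzyloxy]-3-(triisopropylsilyloxy)phenyl}acetate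
Conditions: p-ABSA, DBU, MeCN, 0 °C → rt
Reagents that add atoms: 4-acetamidobenzenesulfonyl azide, CC(=O)Nc1ccc(cc1)S(=O)(=O)N=[N+]=[N-]
Why: Regitz diazo transfer to the benzylic, ester-activated methylene.

Step 18
Reactants: 23 methyl 2-diazo-2-{2-[3,4-bis(triisopropylsilyloxy)benzyloxy]-3-(triisopropylsilyloxy)phenyl}acetate
Product: 24 methyl (2S,3R)-2-[3,4-bis(triisopropylsilyloxy)phenyl]-7-(triisopropylsilyloxy)-2,3-dihydrobenzofuran-3-carboxylate (cis)
Conditions: Rh2(R-PTTL)4, dirhodium tetrakis[N-phthaloyl-(R)-tert-leucinate] (1 mol%), toluene, −60 °C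
Reagents that add atoms: none
Why: Intramolecular 1,5 C–H insertion of the donor/acceptor rhodium carbenoid into the benzylic, α-oxy C–H bond closes the dihydrobenzofuran; this catalyst class is known to give the kinetic cis-2-aryl-3-carboxylate with high enantiocontrol, so C2 (S) and C3 (R) are both set by the chiral dirhodium carboxylate.

Step 19
Reactants: 24 methyl (2S,3R)-2-[3,4-bis(triisopropylsilyloxy)phenyl]-7-(triisopropylsilyloxy)-2,3-dihydrobenzofuran-3-carboxylate
Product: 25 (2S,3R)-2-[3,4-bis(triisopropylsilyloxy)phenyl]-7-(triisopropylsilyloxy)-2,3-dihydrobenzofuran-3-carboxylic acid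
Conditions: Me3SnOH, 1,2-dichloroethane, 80 °C; dilute HCl wash
Reagents that add atoms: trimethyltin hydroxide, C[Sn](C)(C)O
Why: Trimethyltin hydroxide cleaves methyl esters under near-neutral conditions (a method used for epimerisable esters), so the cis C3 centre α to the carbonyl should not be enolised; aryl TIPS ethers should tolerate it.

Step 20
Reactants: 4 2-(trimethylsilyl)ethanol; 26 acryloyl chloride
Product: 27 2-(trimethylsilyl)ethyl acrylate
Conditions: Et3N, CH2Cl2, 0 °C
Reagents that add atoms: none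
Why: O-acylation of a primary alcohol with an acid chloride.

Step 21
Reactants: 25 (2S,3R)-2-[3,4-bis(triisopropylsilyloxy)phenyl]-7-(triisopropylsilyloxy)-2,3-dihydrobenzofuran-3-carboxylic acid; 27 2-(trimethylsilyl)ethyl acrylate
Product: 28 (2S,3R)-2-[3,4-bis(triisopropylsilyloxy)phenyl]-7-(triisopropylsilyloxy)-4-{(E)-3-oxo-3-[2-(trimethylsilyl)ethoxy]prop-1-enyl}-2,3-dihydrobenzofuran-3-carboxylic acid
Conditions: Pd(OAc)2 (10 mol%), Ac-Ile-OH (20 mol%), KHCO3 (2 equiv), O2 (1 atm), t-AmOH, 85 °C
Reagents that add atoms: none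
Why: Carboxylate-directed ortho C–H olefination (divalent palladium with a mono-protected amino acid ligand, O2 as oxidant), precedented on 2-aryl-2,3-dihydrobenzofuran-3-carboxylic acids: the potassium carboxylate directs palladation to C4 through a six-membered palladacycle, syn insertion and β-hydride elimination give the E-acrylate, and the carboxylate form protects C3 from epimerisation.

Step 22
Reactants: 28 (2S,3R)-2-[3,4-bis(triisopropylsilyloxy)phenyl]-7-(triisopropylsilyloxy)-4-{(E)-3-oxo-3-[2-(trimethylsilyl)ethoxy]prop-1-enyl}-2,3-dihydrobenzofuran-3-carboxylic acid; 14 2-(trimethylsilyl)ethyl (3R,4R,5S)-4,5-epoxy-3-hydroxycyclohex-1-ene-1-carboxylate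
Product: 29 2-(trimethylsilyl)ethyl 5-O-{(2S,3R)-2-[3,4-bis(triisopropylsilyloxy)phenyl]-7-(triisopropylsilyloxy)-4-[(E)-3-oxo-3-(2-trimethylsilylethoxy)prop-1-enyl]-2,3-dihydrobenzofuran-3-carbonyl}shikimate (free 3,4-diol)
Conditions: Ti(OiPr)4 (1.5 equiv), CH2Cl2, rt; aqueous tartaric acid work-up
Reagents that add atoms: none
Why: Titanium tetraisopropoxide-mediated regioselective opening of a 2,3-epoxy alcohol by a carboxylic acid at the distal carbon: titanium bound to the C3 hydroxyl and the epoxide delivers the carboxylate to C5 anti to the epoxide oxygen (trans-diaxial), restoring the natural C5 configuration by a second inversion and forming the ester without activating the epimerisable acid.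

Step 23
Reactants: 29 2-(trimethylsilyl)ethyl 5-O-{(2S,3R)-2-[3,4-bis(triisopropylsilyloxy)phenyl]-7-(triisopropylsilyloxy)-4-[(E)-3-oxo-3-(2-trimethylsilylethoxy)prop-1-enyl]-2,3-dihydrobenzofuran-3-carbonyl}shikimate
Product: 30 5-O-{(2S,3R)-4-[(E)-2-carboxyvinyl]-2-(3,4-dihydroxyphenyl)-7-hydroxy-2,3-dihydrobenzofuran-3-carbonyl}shikimic acid (target)
Conditions: TASF (tris(dimethylamino)sulfonium difluorotrimethylsilicate), degassed DMF, 0 °C → rt; dilute HCl to pH 3
Reagents that add atoms: none
Why: Fluoride-induced global desilylation: TASF cleaves the three aryl TIPS ethers and fragments the two TMSE esters (β-elimination to ethene and fluorotrimethylsilane) under anhydrous, weakly basic conditions at low temperature, which should spare the ester linkage, both alkenes and the cis C2/C3 centres.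

**Compound list**

1 | (R)-4-(tert-butyldimethylsilyloxy)cyclopent-2-en-1-one | CC(C)(C)[Si](C)(C)O[C@@H]1CC(=O)C=C1 | starting material
2 | (2S,3R,4R)-4-(tert-butyldimethylsilyloxy)-2,3-dihydroxycyclopentan-1-one | CC(C)(C)[Si](C)(C)O[C@@H]1CC(=O)[C@@H](O)[C@H]1O | intermediate
3 | (2S,3R,4R)-4-(tert-butyldimethylsilyloxy)-2,3-(isopropylidenedioxy)cyclopentan-1-one | CC(C)(C)[Si](C)(C)O[C@@H]1CC(=O)[C@H]2OC(C)(C)O[C@@H]12 | intermediate
4 | 2-(trimethylsilyl)ethanol | C[Si](C)(C)CCO | starting material
5 | bromoacetyl bromide | BrCC(Br)=O | starting material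
6 | 2-(trimethylsilyl)ethyl bromoacetate | C[Si](C)(C)CCOC(=O)CBr | intermediate
7 | 2-(trimethylsilyl)ethyl diazoacetate | C[Si](C)(C)CCOC(=O)C=[N+]=[N-] | intermediate
8 | 2-(trimethylsilyl)ethyl 2-diazo-2-[(2S,3R,4R)-4-(tert-butyldimethylsilyloxy)-1-hydroxy-2,3-(isopropylidenedioxy)cyclopentyl]acetate (C1 epimers) | CC(C)(C)[Si](C)(C)O[C@@H]1CC(O)(C(=[N+]=[N-])C(=O)OCC[Si](C)(C)C)[C@H]2OC(C)(C)O[C@@H]12 | intermediate
9 | 2-(trimethylsilyl)ethyl (3S,4R,5R)-5-(tert-butyldimethylsilyloxy)-3,4-(isopropylidenedioxy)-2-oxocyclohexane-1-carboxylate (C1 epimers) | CC(C)(C)[Si](C)(C)O[C@@H]1CC(C(=O)OCC[Si](C)(C)C)C(=O)[C@H]2OC(C)(C)O[C@@H]12 | intermediate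
10 | 2-(trimethylsilyl)ethyl 5-(tert-butyldimethylsilyloxy)-2-hydroxy-3,4-(isopropylidenedioxy)cyclohexane-1-carboxylate (C1/C2 diastereomers) | CC(C)(C)[Si](C)(C)O[C@@H]1CC(C(=O)OCC[Si](C)(C)C)C(O)[C@H]2OC(C)(C)O[C@@H]12 | intermediate
11 | C2 methanesulfonate of 10 | CC(C)(C)[Si](C)(C)O[C@@H]1CC(C(=O)OCC[Si](C)(C)C)C(OS(C)(=O)=O)[C@H]2OC(C)(C)O[C@@H]12 | intermediate (not isolated)
12 | 2-(trimethylsilyl)ethyl 5-O-(tert-butyldimethylsilyl)-3,4-O-isopropylidene-shikimate | CC(C)(C)[Si](C)(C)O[C@@H]1CC(C(=O)OCC[Si](C)(C)C)=C[C@H]2OC(C)(C)O[C@@H]12 | intermediate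
13 | 2-(trimethylsilyl)ethyl shikimate, (3R,4S,5R) | O[C@@H]1CC(C(=O)OCC[Si](C)(C)C)=C[C@@H](O)[C@H]1O | intermediate
14 | 2-(trimethylsilyl)ethyl (3R,4R,5S)-4,5-epoxy-3-hydroxycyclohex-1-ene-1-carboxylate | O[C@@H]1C=C(C(=O)OCC[Si](C)(C)C)C[C@@H]2O[C@H]12 | intermediate
15 | 2-(allyloxy)phenol | C=CCOc1ccccc1O | starting material
16 | 1-(allyloxy)-2-(triisopropylsilyloxy)benzene | C=CCOc1ccccc1O[Si](C(C)C)(C(C)C)C(C)C | intermediate
17 | 2-allyl-6-(triisopropylsilyloxy)phenol | C=CCc1cccc(O[Si](C(C)C)(C(C)C)C(C)C)c1O | intermediate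
18 | 3,4-dihydroxybenzaldehyde | O=Cc1ccc(O)c(O)c1 | starting material
19 | 3,4-bis(triisopropylsilyloxy)benzaldehyde | O=Cc1ccc(O[Si](C(C)C)(C(C)C)C(C)C)c(O[Si](C(C)C)(C(C)C)C(C)C)c1 | intermediate
20 | [3,4-bis(triisopropylsilyloxy)phenyl]methanol | OCc1ccc(O[Si](C(C)C)(C(C)C)C(C)C)c(O[Si](C(C)C)(C(C)C)C(C)C)c1 | intermediate
21 | 1-allyl-2-{[3,4-bis(triisopropylsilyloxy)benzyl]oxy}-3-(triisopropylsilyloxy)benzene | C=CCc1cccc(O[Si](C(C)C)(C(C)C)C(C)C)c1OCc1ccc(O[Si](C(C)C)(C(C)C)C(C)C)c(O[Si](C(C)C)(C(C)C)C(C)C)c1 | intermediate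
22 | methyl 2-{2-[3,4-bis(triisopropylsilyloxy)benzyloxy]-3-(triisopropylsilyloxy)phenyl}acetate | COC(=O)Cc1cccc(O[Si](C(C)C)(C(C)C)C(C)C)c1OCc1ccc(O[Si](C(C)C)(C(C)C)C(C)C)c(O[Si](C(C)C)(C(C)C)C(C)C)c1 | intermediate
23 | methyl 2-diazo-2-{2-[3,4-bis(triisopropylsilyloxy)benzyloxy]-3-(triisopropylsilyloxy)phenyl}acetate | COC(=O)C(=[N+]=[N-])c1cccc(O[Si](C(C)C)(C(C)C)C(C)C)c1OCc1ccc(O[Si](C(C)C)(C(C)C)C(C)C)c(O[Si](C(C)C)(C(C)C)C(C)C)c1 | intermediate
24 | methyl (2S,3R)-2-[3,4-bis(triisopropylsilyloxy)phenyl]-7-(triisopropylsilyloxy)-2,3-dihydrobenzofuran-3-carboxylate | c1ccc(O[Si](C(C)C)(C(C)C)C(C)C)c2c1[C@@H](C(=O)OC)[C@@H](c1ccc(O[Si](C(C)C)(C(C)C)C(C)C)c(O[Si](C(C)C)(C(C)C)C(C)C)c1)O2 | intermediate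
25 | (2S,3R)-2-[3,4-bis(triisopropylsilyloxy)phenyl]-7-(triisopropylsilyloxy)-2,3-dihydrobenzofuran-3-carboxylic acid | c1ccc(O[Si](C(C)C)(C(C)C)C(C)C)c2c1[C@@H](C(=O)O)[C@@H](c1ccc(O[Si](C(C)C)(C(C)C)C(C)C)c(O[Si](C(C)C)(C(C)C)C(C)C)c1)O2 | intermediate
26 | acryloyl chloride | C=CC(=O)Cl | starting material
27 | 2-(trimethylsilyl)ethyl acrylate | C=CC(=O)OCC[Si](C)(C)C | intermediate
28 | (2S,3R)-2-[3,4-bis(triisopropylsilyloxy)phenyl]-7-(triisopropylsilyloxy)-4-{(E)-3-oxo-3-[2-(trimethylsilyl)ethoxy]prop-1-enyl}-2,3-dihydrobenzofuran-3-carboxylic acid | C[Si](C)(C)CCOC(=O)/C=C/c1ccc(O[Si](C(C)C)(C(C)C)C(C)C)c2c1[C@@H](C(=O)O)[C@@H](c1ccc(O[Si](C(C)C)(C(C)C)C(C)C)c(O[Si](C(C)C)(C(C)C)C(C)C)c1)O2 | intermediate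
29 | 2-(trimethylsilyl)ethyl 5-O-acyl shikimate with free 3,4-diol (acyl = the acid residue of 28) | C[Si](C)(C)CCOC(=O)/C=C/c1ccc(O[Si](C(C)C)(C(C)C)C(C)C)c2c1[C@@H](C(=O)O[C@@H]1CC(C(=O)OCC[Si](C)(C)C)=C[C@@H](O)[C@H]1O)[C@@H](c1ccc(O[Si](C(C)C)(C(C)C)C(C)C)c(O[Si](C(C)C)(C(C)C)C(C)C)c1)O2 | intermediate
30 | 5-O-{(2S,3R)-4-[(E)-2-carboxyvinyl]-2-(3,4-dihydroxyphenyl)-7-hydroxy-2,3-dihydrobenzofuran-3-carbonyl}shikimic acid | O=C(O)/C=C/c1ccc(O)c2c1[C@@H](C(=O)O[C@@H]1CC(C(=O)O)=C[C@@H](O)[C@H]1O)[C@@H](c1ccc(O)c(O)c1)O2 | target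

**Count and risks**

Total steps: 23. Longest linear sequence: 10 steps (1 → 2 → 3 → 8 → 9 → 10 → 12 → 13 → 14 → 29 → 30; the branch from 15 is equally long).

Steps most likely to fail:

1. Step 22. The hindered carboxylate may attack the titanium-bound epoxide too slowly, isopropoxide may be delivered instead, or the new acyl group may migrate to O4 on the titanium diolate. Fallback (acylation instead of epoxide opening): setting out from 12, the TBS ether alone is cleaved with HF·pyridine (THF/pyridine, 0 °C → rt) to give 2-(trimethylsilyl)ethyl 3,4-O-isopropylidene-shikimate F1. F1 is acylated with acid 28 by carbodiimide coupling (EDC·HCl, catalytic DMAP, CH2Cl2, −20 → 0 °C, kept short and cold to limit enolisation of the activated acid) to give the 5-O-acyl 3,4-O-isopropylidene ester F2. 80% aqueous AcOH at 40 °C removes the acetonide and the sequence comes back to the route at 29.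

2. Step 6. The oxygen-bearing ring carbon may migrate in competition with the CH2 (regioisomeric β-keto ester), or the carbenoid may be diverted to O–H insertion. Fallback (Lewis acid-promoted insertion instead of a metal carbene): setting out from ketone 3, direct treatment with diazoacetate 7 and BF3·OEt2 (CH2Cl2, −78 → −20 °C) adds the diazo carbon to the activated carbonyl; in the resulting diazonium betaine the less substituted CH2 migrates antiperiplanar to the departing N2. This comes back to the route at 9 without passing through 8.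

3. Step 23. Fluoride basicity may cause migration of the acyl group from O5 to the free O4, partial enolisation at C3 of the dihydrobenzofuran, or air oxidation of the freed catechol. Fallback (diol masked during the fluoride step): setting out from 29, 2,2-dimethoxypropane/PPTS converts the 3,4-diol into the 5-O-acyl 3,4-O-isopropylidene ester F2. TASF (DMF, 0 °C) then frees the two acids and three phenols to give the 3,4-O-isopropylidene derivative of the target F3. 80% aqueous AcOH at 40 °C removes the acetonide and the sequence comes back to the route at 30.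

**Further compounds**

F1 | step 22 | 2-(trimethylsilyl)ethyl 3,4-O-isopropylidene-shikimate | O[C@@H]1CC(C(=O)OCC[Si](C)(C)C)=C[C@H]2OC(C)(C)O[C@@H]12
F2 | step 22 | 2-(trimethylsilyl)ethyl 5-O-acyl-3,4-O-isopropylidene-shikimate (acyl = the acid residue of 28) | C[Si](C)(C)CCOC(=O)/C=C/c1ccc(O[Si](C(C)C)(C(C)C)C(C)C)c2c1[C@@H](C(=O)O[C@@H]1CC(C(=O)OCC[Si](C)(C)C)=C[C@H]3OC(C)(C)O[C@@H]13)[C@@H](c1ccc(O[Si](C(C)C)(C(C)C)C(C)C)c(O[Si](C(C)C)(C(C)C)C(C)C)c1)O2
F0 | step 6 | none | none
F3 | step 23 | 3,4-O-isopropylidene derivative of target 30 | O=C(O)/C=C/c1ccc(O)c2c1[C@@H](C(=O)O[C@@H]1CC(C(=O)O)=C[C@H]3OC(C)(C)O[C@@H]13)[C@@H](c1ccc(O)c(O)c1)O2
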